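Stop this flask by hand rather than leave it for the full 4.0 d: that is the decision to test.

common to all: starting material 0.30 M; free catalyst 15 mM

| charge | second substrate | coupling partner | remark | time |
|---|---|---|---|---|
| Thursday's | 0.60 M | 0.45 M | run made earlier |  |
| flask | 0.600 M | 0.300 M |  | 4.0 d |

Thursday's run (percent of the starting material charged)

| time / h | target / % | starting material / % |
|---|---|---|
| 1.50 | 22.0 | 62.3 |
| 3.00 | 32.6 | 43.4 |
| 5.00 | 38.2 | 27.6 |
| 10.0 | 39.0 | 17.5 |
| 20.0 | 33.6 | 10.5 |

(standard deviation of a reading: 1 percentage point)

1. time, not beyond 4.0 d, at which the flask holds most target
2. the amount of target, in percent of the starting material charged, at that time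

- what was read earlier has a scatter of 1 percentage point, one standard deviation
- a reading or a percentage of target counts all its forms, free or not

Take Thursday's run slowly. In the first 1.50 h, starting material drops to 62.3% and target climbs to 22.0%. From 5.00 h to 10.0 h the target reading moves by 0.8 percentage points. From 10.0 h to 20.0 h, starting material loses 7 points and target 5.4 points, equal within the scatter, so the two seem to vanish together, one for one. The balance D, target minus starting material in percent of the charge, therefore stands still there within the scatter: 22 points, then 23 points.

My own reckoning assumes that Thursday's coupling partner had stopped making target by 10.0 h. Each target formed costs one starting material, so D equals twice the gross target G minus 100 points, and the common loss leaves it unchanged. Thursday's mean D of 22 points gives G of 61.1%. Over the partner charge, that gives 0.408 for s, the partner share, the fraction of charged coupling partner that becomes target.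

With the same second substrate, and s taken as unchanged, this flask should reach D of −18 points once its partner has stopped making target. From then on, negative D means starting material outlasts target, so waiting costs target. Scaling Thursday's readings by the partner charge, on the assumption that partner is used at Thursday's pace, puts the peak near 26.0%, between 0.139 d and 0.278 d.

The forecast says 0.42 d and 34%, later and higher than my reckoning: “Target formation falls to equal its loss near 10 h, at about 34–35%.”

The flask gives 0.216 d and 23.2%.

    starting material + free catalyst ⇌ catalyst intermediate A (K = 25.0 L mol⁻¹, k = 0.0230 L mol⁻¹ s⁻¹)
    coupling partner + catalyst intermediate A → free catalyst + target (k = 0.00580 L mol⁻¹ s⁻¹)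
    second substrate + free catalyst ⇌ catalyst intermediate B (K = 1.90 L mol⁻¹, k = 0.0240 L mol⁻¹ s⁻¹)
    coupling partner + catalyst intermediate B → free catalyst + second product (k = 0.0220 L mol⁻¹ s⁻¹)
    crystals ⇌ target, rate k5*(cs5 - [target]) while solid is left; crystals form when [target] > cs5 (solubility = 28.0 mM, k = 0.00230 s⁻¹)
    starting material + target → side product (k = 5.60 × 10⁻⁴ L mol⁻¹ s⁻¹)

With coupling partner, the limiting reagent, at 0%, the flask ends at 0.103% target beside 8.24% starting material. Its D of −8.1 points is negative as reckoned, but less negative than −18 points, and its partner share, what the 0.164 M of second product leaves of the partner charge, is 0.453. A neighbouring flask charged with 0.24 M of second substrate has 0.110 M of second product, so a share of 0.634, which the same reckoning turns into a positive D of 27 points. After a best of 39.2%, it still holds 27.2% target at 4.00 d, beside 0.239% starting material.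

The runs stem from a simulated flask for substances that don't exist, and the scatter is random.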